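**Strategy.** Ring B is disconnected at C6–C7 and at the C5–Br bond. The secondary C5 bromide sits next to quaternary C4a, where substitution fails, but C5 is exactly where the radical ends up after a 6-endo closure of a C7 radical (next to the C8 ketone) onto a C5=C6 vinyl group on C4a. A copper-mediated bromine atom-transfer cyclization therefore forms C6–C7, ring B and the C5–Br bond in one operation. Its precursor is a ring A bromomethyl ketone with a vinyl group on C4a, a triethylsilyl ether on C8a and an acetonide joining the C2 and C5' oxygens. Ring C comes from (−)-bornyl acetate, ring A from ring-closing enyne metathesis.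

Key step: step 20

Remark: decalin atoms are C1–C8a (ring A C1–C4, ring B C5–C8), ring C atoms are C1'–C5' (C1' on C2, C2' CMe2, C3' CHBr, C5' CHO); β is the face of the C4a methyl (decalin) or of the C5' oxygen (ring C); C1, C2, C4 of (1S,2R,4S)-bornyl acetate become C1', C5', C3'; TBS = tert-butyldimethylsilyl, TES = triethylsilyl; propynal is taken as commercial.

Step 1
Reactants: 1 (−)-bornyl acetate
Product: 2 5-oxobornyl acetate
Conditions: CrO3, AcOH, Ac2O, rt
Reagents that add atoms: chromium trioxide, O=[Cr](=O)=O
Why: Oxidation of an unactivated methylene by hexavalent chromium: the acetate deactivates C2 and C3 and the C5 methylene is the exposed one, so the known 5-ketone should form without touching a stereocentre.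

Step 2
Reactants: 2 5-oxobornyl acetate
Product: 3 5-oxoborneol
Conditions: K2CO3, MeOH, rt
Reagents that add atoms: none
Why: Base-catalysed transesterification frees the endo alcohol; the acetate is exchanged because an acyloxy group β to the later C3' ketone would be a leaving group.

Step 3
Reactants: 3 5-oxoborneol
Product: 4 5-oxoborneol TBS ether
Conditions: TBSCl, imidazole, DMF, 40 °C
Reagents that add atoms: tert-butyldimethylsilyl chloride, CC(C)(C)[Si](C)(C)Cl
Why: Silylation of the hindered endo alcohol gives an ether that tolerates the enolate, radical and hydrogenation conditions that follow.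

Step 4
Reactants: 4 5-oxoborneol TBS ether
Product: 6 ring C aldehyde acid, via silyl enol ether 5 (not isolated)
Conditions: LiN(i-Pr)2, THF, −78 °C; Me3SiCl; then O3, CH2Cl2, −78 °C; Me2S
Reagents that add atoms: ozone, [O-][O+]=O
Why: Enolization can only occur toward C6 (C4 is a bridgehead), and ozonolysis of the silyl enol ether cleaves C5–C6 to the C1' aldehyde and the C3' acid, which stay cis to each other and to the C5' oxygen because they were the two-carbon bridge and the endo substituent of the bicycle.

Step 5
Reactants: 6 ring C aldehyde acid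
Product: 7 ring C cyano acid
Conditions: I2, aq. NH3, THF, rt
Reagents that add atoms: ammonia, N
Why: Oxidative conversion of an aldehyde into a nitrile with iodine in aqueous ammonia (via the N-iodo aldimine) masks the future C2 carbon as a group inert to thiyl radicals, phosphorus halides and hydrogenation.

Step 6
Reactants: 7 ring C cyano acid
Product: 10 ring C ketone, via Barton ester 8 (not isolated), via hydroperoxide 9 (not isolated)
Conditions: N-hydroxypyridine-2-thione, DCC, DMAP (cat.), CH2Cl2, dark; t-BuSH, O2, hν, 0 °C; then TsCl, pyridine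
Reagents that add atoms: dioxygen, O=O
Why: Barton decarboxylation of the thiohydroxamate ester under oxygen with a thiol chain carrier gives the C3' hydroperoxide, and sulfonylation–elimination gives the nor-ketone; the C3' configuration is erased on purpose.

Step 7
Reactants: 10 ring C ketone
Product: 11 ring C alkenyl bromide
Conditions: P(OPh)3, Br2, Et3N, CH2Cl2, −60 °C to reflux
Reagents that add atoms: bromine, BrBr
Why: Conversion of an enolizable ketone into the alkenyl bromide with the triphenyl phosphite–bromine reagent; only C4' carries α-hydrogens (C2' is quaternary), so the double bond can only form as C3'=C4'.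

Step 8
Reactants: 11 ring C alkenyl bromide
Product: 12 ring C bromide
Conditions: H2 (1 atm), Rh/Al2O3, EtOAc, rt
Reagents that add atoms: none
Why: Heterogeneous syn hydrogenation should occur on the α face, opposite the bulky silyloxy group on the allylic carbon C5', which puts the C3' hydrogen α and the bromine β, cis to the C5' oxygen and the nitrile; rhodium on alumina is chosen as the catalyst least prone to C–Br hydrogenolysis.

Step 9
Reactants: 12 ring C bromide
Product: 15 ring C hydroxy methyl ketone, via lithium ketimide 13 (not isolated), via silyl ether ketone 14 (not isolated)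
Conditions: MeLi, Et2O, 0 °C to rt; then 3 M HCl, THF/MeOH, 40 °C
Reagents that add atoms: methyllithium, [Li]C; water, O
Why: Addition of an organolithium to a nitrile stops at the ketimide, and aqueous acid hydrolyses it to the methyl ketone and removes the silyl ether in the same operation; the cis bromide cannot be displaced internally because the nitrogen and oxygen anions lie on its own face.

Step 10
Reactants: 15 ring C hydroxy methyl ketone; 16 propynal
Product: 17 aldol adduct
Conditions: LiN(i-Pr)2 (2.2 equiv), THF, −78 °C; 16; aq. NH4Cl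
Reagents that add atoms: propynal (16), C#CC=O
Why: Aldol addition of the lithium enolate, which can form only at the methyl group, to the aldehyde carbonyl; the new carbinol carbon C8a forms as a mixture of epimers that converges on oxidation in step 16.

Step 11
Reactants: 17 aldol adduct
Product: 18 propargylic TBS ether
Conditions: TBSCl (1.1 equiv), imidazole, CH2Cl2, 0 °C
Reagents that add atoms: tert-butyldimethylsilyl chloride, CC(C)(C)[Si](C)(C)Cl
Why: Selective silylation: the propargylic alcohol is far less hindered than the C5' hydroxyl next to quaternary C1'.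

Step 12
Reactants: 18 propargylic TBS ether
Product: 19 allyl carbinol
Conditions: allylmagnesium bromide (4 equiv), Et2O, −78 °C; aq. NH4Cl
Reagents that add atoms: allylmagnesium bromide, C=CC[Mg]Br
Why: Chelation-controlled Grignard addition: the magnesium alkoxide of the C5' hydroxyl binds the ketone oxygen, C2' sits axial on the six-membered chelate, and the allyl group (future C3 and C4) adds to the open face anti to C2' (also the Felkin–Anh sense), which sets C2 as in the target.

Step 13
Reactants: 19 allyl carbinol
Product: 20 enyne acetonide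
Conditions: 2-methoxypropene, PPTS, CH2Cl2, 0 °C to rt
Reagents that add atoms: 2-methoxypropene, COC(C)=C
Why: Acid-catalysed ketalization of the 1,3-diol (C5' and C2 oxygens) gives the six-membered acetonide cis-fused to ring C.

Step 14
Reactants: 20 enyne acetonide
Product: 21 ring A diene
Conditions: second-generation Grubbs catalyst (5 mol %), ethylene (1 atm), toluene, 60 °C
Reagents that add atoms: none
Why: Ring-closing enyne metathesis of the 1,7-enyne gives ring A as a 1-vinylcyclohexene, so that C4a already carries the vinyl group that becomes C5 and C6.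

Step 15
Reactants: 21 ring A diene
Product: 22 ring A dienol
Conditions: Bu4NF, THF, 0 °C to rt
Reagents that add atoms: none
Why: Fluoride cleavage of the secondary silyl ether.

Step 16
Reactants: 22 ring A dienol
Product: 23 ring A dienone
Conditions: Dess–Martin periodinane, NaHCO3, CH2Cl2, 0 °C
Reagents that add atoms: none
Why: Periodinane oxidation of the allylic alcohol under buffered, non-basic conditions, so that the acetonide oxygen β to the new ketone is not eliminated.

Step 17
Reactants: 23 ring A dienone
Product: 25 C4a-methyl ketone, via lithium dienolate 24 (not isolated)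
Conditions: LiBH(s-Bu)3, THF, −78 °C; then MeI, DMPU, −78 to 0 °C
Reagents that add atoms: iodomethane, CI
Why: Conjugate reduction with a hindered borohydride gives the C8a–C4a enolate regiospecifically, and alkylation of this dienolate at its α carbon (reductive alkylation of an enone) should occur axially on the β face of the half-chair that keeps ring C equatorial on C2, setting C4a with methyl β and vinyl equatorial.

Step 18
Reactants: 25 C4a-methyl ketone; 26 ethyl vinyl ether
Product: 28 α-hydroxy methyl ketone, via enol ether adduct 27 (not isolated)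
Conditions: 26, t-BuLi, THF, −78 to 0 °C; CeCl3, −78 °C; 25; then 0.5 M HCl, THF, 0 °C
Reagents that add atoms: ethyl vinyl ether (26), CCOC=C; water, O
Why: Addition of an acyl anion equivalent (1-ethoxyvinylcerium, too weakly basic to enolize toward C1) should occur equatorially from the β face because the axial acetonide oxygen on C2 blocks axial attack, giving C8a with oxygen axial (α), and mild acid unmasks the methyl ketone.

Step 19
Reactants: 28 α-hydroxy methyl ketone
Product: 30 bromomethyl ketone, via bis-silyl enol ether 29 (not isolated)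
Conditions: Et3SiOTf (3 equiv), Et3N, CH2Cl2, −78 to 0 °C; then NBS, THF, −78 °C
Reagents that add atoms: triethylsilyl trifluoromethanesulfonate, CC[Si](CC)(CC)OS(=O)(=O)C(F)(F)F; N-bromosuccinimide, BrN1C(=O)CCC1=O
Why: The silyl triflate silylates the tertiary alcohol and converts the methyl ketone into its only possible enol silyl ether (C8a is quaternary), which N-bromosuccinimide brominates at C7.

Step 20
Reactants: 30 bromomethyl ketone
Product: 31 trans-fused 5-bromo-8a-silyloxy decalin-8-one
Conditions: CuBr2 (10 mol %), tris(2-pyridylmethyl)amine (10 mol %), Et4NBF4 (0.1 M), MeCN, divided cell, glassy-carbon cathode, potential held at the half-wave potential of the copper couple, 40 °C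
Reagents that add atoms: none
Why: Cathodically generated monovalent copper abstracts bromine from the bromomethyl ketone, the electrophilic C7 radical next to the C8 carbonyl adds to the terminal vinyl carbon C6, and the secondary C5 radical takes bromine back from the divalent copper bromide complex, which the cathode reduces again. The closest known reaction type is copper-catalysed atom-transfer radical cyclization of α-halo carbonyl compounds with electrochemical catalyst regeneration. Ring B closes in the 6-endo-trig mode, favoured over 5-exo because the carbonyl lies inside the forming ring and the internal vinyl carbon C5 is neopentylic; the trans ring fusion is already fixed by C4a and C8a. The new C5 stereocentre is set in the bromine transfer: the axial triethylsilyloxy group on C8a blocks the α face, so the bulky copper bromide complex should deliver bromine to the β face and the bromide ends up equatorial. The step needs activation of the α-keto C–Br bond only, which is secured by a potential too mild to reduce the secondary alkyl bromides on C3' and C5.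

Step 21
Reactants: 31 trans-fused 5-bromo-8a-silyloxy decalin-8-one
Product: 32 protected C8 methyl carbinol
Conditions: MeMgBr, CeCl3, THF, −78 to 0 °C; aq. NH4Cl
Reagents that add atoms: methylmagnesium bromide, C[Mg]Br
Why: Cerium-modified Grignard 1,2-addition (too weakly basic to enolize the γ-bromo ketone): the axial C4a methyl blocks the β face in a 1,3-diaxial sense, so methyl should enter equatorially from the α face and the C8 hydroxyl becomes axial (β).

Step 22
Reactants: 32 protected C8 methyl carbinol
Product: 33 target CNP0390567.2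
Conditions: 48% aq. HF, MeCN, rt
Reagents that add atoms: none
Why: Aqueous hydrogen fluoride cleaves the tertiary silyl ether and hydrolyses the acetonide in one operation under conditions too mild for pinacol rearrangement of the C8/C8a diol.

**Compound list**

1 | (−)-bornyl acetate, (1S,2R,4S)-1,7,7-trimethylbicyclo[2.2.1]heptan-2-yl acetate (endo) | CC(=O)O[C@@H]1C[C@@H]2CC[C@@]1(C)C2(C)C | starting material
2 | 5-oxobornyl acetate, endo-2-acetoxy-1,7,7-trimethylbicyclo[2.2.1]heptan-5-one | CC(=O)O[C@@H]1C[C@@H]2C(=O)C[C@@]1(C)C2(C)C | intermediate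
3 | 5-oxoborneol, endo-2-hydroxy-1,7,7-trimethylbicyclo[2.2.1]heptan-5-one | O[C@@H]1C[C@@H]2C(=O)C[C@@]1(C)C2(C)C | intermediate
4 | 5-oxoborneol TBS ether | CC(C)(C)[Si](C)(C)O[C@@H]1C[C@@H]2C(=O)C[C@@]1(C)C2(C)C | intermediate
5 | silyl enol ether of 4 (C5=C6, 5-trimethylsilyloxy) | CC(C)(C)[Si](C)(C)O[C@@H]1C[C@@H]2C(O[Si](C)(C)C)=C[C@@]1(C)C2(C)C | intermediate
6 | ring C aldehyde acid, 4-(TBS-oxy)-3-formyl-2,2,3-trimethylcyclopentane-1-carboxylic acid; carboxyl (C3'), formyl (C1') and silyloxy (C5') all cis | CC1(C)[C@@H](C(=O)O)C[C@@H](O[Si](C)(C)C(C)(C)C)[C@@]1(C)C=O | intermediate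
7 | ring C cyano acid, 3-cyano analogue of 6 | CC1(C)[C@@H](C(=O)O)C[C@@H](O[Si](C)(C)C(C)(C)C)[C@@]1(C)C#N | intermediate
8 | Barton ester, O-acyl N-hydroxypyridine-2-thione of 7 | CC1(C)[C@@H](C(=O)ON2C=CC=CC2=S)C[C@@H](O[Si](C)(C)C(C)(C)C)[C@@]1(C)C#N | intermediate
9 | C3' hydroperoxide (both C3' epimers) | CC1(C)C(OO)C[C@@H](O[Si](C)(C)C(C)(C)C)[C@@]1(C)C#N | intermediate
10 | ring C ketone, 2-(TBS-oxy)-1,5,5-trimethyl-4-oxocyclopentane-1-carbonitrile; nitrile and silyloxy cis | CC1(C)C(=O)C[C@@H](O[Si](C)(C)C(C)(C)C)[C@@]1(C)C#N | intermediate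
11 | ring C alkenyl bromide, 3-bromo-5-(TBS-oxy)-1,2,2-trimethylcyclopent-3-ene-1-carbonitrile; nitrile and silyloxy cis | CC1(C)C(Br)=C[C@@H](O[Si](C)(C)C(C)(C)C)[C@@]1(C)C#N | intermediate
12 | ring C bromide, 3-bromo-5-(TBS-oxy)-1,2,2-trimethylcyclopentane-1-carbonitrile; bromide, silyloxy and nitrile all cis | CC1(C)[C@@H](Br)C[C@@H](O[Si](C)(C)C(C)(C)C)[C@@]1(C)C#N | intermediate
13 | lithium ketimide from 12 | CC1(C)[C@@H](Br)C[C@@H](O[Si](C)(C)C(C)(C)C)[C@@]1(C)C(C)=N[Li] | intermediate
14 | silyl ether ketone, TBS ether of 15 | CC1(C)[C@@H](Br)C[C@@H](O[Si](C)(C)C(C)(C)C)[C@@]1(C)C(C)=O | intermediate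
15 | ring C hydroxy methyl ketone, 1-[(1S,3S,5R)-3-bromo-5-hydroxy-1,2,2-trimethylcyclopentyl]ethan-1-one | CC1(C)[C@@H](Br)C[C@@H](O)[C@@]1(C)C(C)=O | intermediate
16 | propynal | C#CC=O | starting material
17 | aldol adduct, 1-(ring C)-3-hydroxypent-4-yn-1-one (both C8a epimers) | CC1(C)[C@@H](Br)C[C@@H](O)[C@@]1(C)C(=O)CC(O)C#C | intermediate
18 | propargylic TBS ether of 17 | CC1(C)[C@@H](Br)C[C@@H](O)[C@@]1(C)C(=O)CC(O[Si](C)(C)C(C)(C)C)C#C | intermediate
19 | allyl carbinol, tertiary alcohol at C2 (configured as in the target) bearing ring C, allyl and the 2-(TBS-oxy)but-3-ynyl chain | CC1(C)[C@@H](Br)C[C@@H](O)[C@@]1(C)[C@](O)(CC=C)CC(O[Si](C)(C)C(C)(C)C)C#C | intermediate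
20 | enyne acetonide, acetonide of 19 across the C5' and C2 oxygens | CC1(C)[C@@H](Br)C[C@H]2OC(C)(C)O[C@@](CC=C)(CC(O[Si](C)(C)C(C)(C)C)C#C)[C@@]12C | intermediate
21 | ring A diene, C4=C4a ring alkene, vinyl on C4a, TBS-oxy on C8a, spiro acetonide at C2 | CC1(C)[C@@H](Br)C[C@H]2OC(C)(C)O[C@]3(CC=C(C=C)C(O[Si](C)(C)C(C)(C)C)C3)[C@@]12C | intermediate
22 | ring A dienol, C8a alcohol of 21 | CC1(C)[C@@H](Br)C[C@H]2OC(C)(C)O[C@]3(CC=C(C=C)C(O)C3)[C@@]12C | intermediate
23 | ring A dienone, C8a ketone with C4a=C4 and vinyl on C4a | CC1(C)[C@@H](Br)C[C@H]2OC(C)(C)O[C@]3(CC=C(C=C)C(=O)C3)[C@@]12C | intermediate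
24 | lithium dienolate (C8a–O–Li, C8a=C4a, vinyl on C4a) | CC1(C)[C@@H](Br)C[C@H]2OC(C)(C)O[C@]3(CCC(C=C)=C(O[Li])C3)[C@@]12C | intermediate
25 | C4a-methyl ketone, C8a ketone with β-methyl and vinyl on C4a | CC1(C)[C@@H](Br)C[C@H]2OC(C)(C)O[C@]3(CC[C@@](C)(C=C)C(=O)C3)[C@@]12C | intermediate
26 | ethyl vinyl ether | CCOC=C | starting material
27 | enol ether adduct, C8a tertiary alcohol bearing 1-ethoxyvinyl | CC1(C)[C@@H](Br)C[C@H]2OC(C)(C)O[C@]3(CC[C@@](C)(C=C)[C@](O)(C(=C)OCC)C3)[C@@]12C | intermediate
28 | α-hydroxy methyl ketone, C8a α-hydroxyl and β-acetyl | CC1(C)[C@@H](Br)C[C@H]2OC(C)(C)O[C@]3(CC[C@@](C)(C=C)[C@](O)(C(C)=O)C3)[C@@]12C | intermediate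
29 | bis-silyl enol ether, C8a TES ether and TES enol ether of the acetyl group | CC1(C)[C@@H](Br)C[C@H]2OC(C)(C)O[C@]3(CC[C@@](C)(C=C)[C@](O[Si](CC)(CC)CC)(C(=C)O[Si](CC)(CC)CC)C3)[C@@]12C | intermediate
30 | bromomethyl ketone (key-step precursor), C4a vinyl, C8a TES ether | CC1(C)[C@@H](Br)C[C@H]2OC(C)(C)O[C@]3(CC[C@@](C)(C=C)[C@](O[Si](CC)(CC)CC)(C(=O)CBr)C3)[C@@]12C | intermediate
31 | trans-fused 5β-bromo-8a-silyloxy decalin-8-one (key-step product) | CC1(C)[C@@H](Br)C[C@H]2OC(C)(C)O[C@]3(CC[C@@]4(C)[C@H](Br)CCC(=O)[C@]4(O[Si](CC)(CC)CC)C3)[C@@]12C | intermediate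
32 | protected C8 methyl carbinol (8α-methyl, 8β-hydroxyl) | CC1(C)[C@@H](Br)C[C@H]2OC(C)(C)O[C@]3(CC[C@@]4(C)[C@H](Br)CC[C@](C)(O)[C@]4(O[Si](CC)(CC)CC)C3)[C@@]12C | intermediate
33 | CNP0390567.2, (2S,4aR,5R,8S,8aS)-5-bromo-2-[(1S,3S,5R)-3-bromo-5-hydroxy-1,2,2-trimethylcyclopentyl]-4a,8-dimethyldecahydronaphthalene-2,8,8a-triol | CC1(C)[C@@H](Br)C[C@@H](O)[C@@]1(C)[C@]1(O)CC[C@@]2(C)[C@H](Br)CC[C@](C)(O)[C@]2(O)C1 | target

**Totals**

Total step count: 22. Longest linear sequence: 22 steps (1 to 33).

**Steps most likely to fail**

1. Step 20. The C7 radical may be reduced by monovalent copper or at the cathode before it cyclizes, so that bromine is lost without ring closure, or bromine may be delivered to the α face of C5. Fallback with a different radical carrier: from 30, displacement of the α-keto bromide with potassium O-ethyl xanthate would give the S-(2-oxoalkyl) xanthate F1. Heating with dilauroyl peroxide in 1,2-dichloroethane should effect the degenerative xanthate-transfer 6-endo cyclization to the C5 xanthate F2. Radical exchange of the xanthate for bromine with ethyl 2-bromo-2-methylpropanoate and dilauroyl peroxide then leads back to 31.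

2. Step 8. Hydrogenolysis of the vinylic C–Br bond may compete with saturation of the double bond, or the two faces may be poorly discriminated. Fallback that delivers the C3' hydrogen as an atom: from 10, condensation with hydrazine would give the hydrazone F3. Oxidation with CuBr2 and Et3N should give the geminal dibromide F4. One equivalent of Bu3SnH (Et3B, air, −78 °C) removes one bromine; the α-bromo radical should take hydrogen on the less hindered α face, and the route is rejoined at 12.

3. Step 12. Allylmagnesium reagents add very fast, so addition may outrun chelate organization and erode facial selectivity at C2. Fallback by intramolecular delivery: from 18, silylation of the C5' hydroxyl with allyl(chloro)dimethylsilane and imidazole would give the allyldimethylsilyl ether F5. TiCl4 at −78 °C should transfer the allyl group from silicon to the ketone from the side of the C5' oxygen, and the alkoxide closes onto silicon to give the cyclic dimethylsilylene F6. HF·pyridine releases the diol 19.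

**Further compounds**

F1 | step 20 | S-(2-oxoalkyl) O-ethyl xanthate from 30 | CC1(C)[C@@H](Br)C[C@H]2OC(C)(C)O[C@]3(CC[C@@](C)(C=C)[C@](O[Si](CC)(CC)CC)(C(=O)CSC(=S)OCC)C3)[C@@]12C
F2 | step 20 | C5 xanthate of the cyclized decalin-8-one (either C5 epimer) | CC1(C)[C@@H](Br)C[C@H]2OC(C)(C)O[C@]3(CC[C@@]4(C)C(SC(=S)OCC)CCC(=O)[C@]4(O[Si](CC)(CC)CC)C3)[C@@]12C
F3 | step 8 | hydrazone of ketone 10 | CC1(C)C(=NN)C[C@@H](O[Si](C)(C)C(C)(C)C)[C@@]1(C)C#N
F4 | step 8 | C3' geminal dibromide | CC1(C)C(Br)(Br)C[C@@H](O[Si](C)(C)C(C)(C)C)[C@@]1(C)C#N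
F5 | step 12 | C5' allyldimethylsilyl ether of 18 | CC1(C)[C@@H](Br)C[C@@H](O[Si](C)(C)CC=C)[C@@]1(C)C(=O)CC(O[Si](C)(C)C(C)(C)C)C#C
F6 | step 12 | cyclic dimethylsilylene of diol 19 (C5' and C2 oxygens) | CC1(C)[C@@H](Br)C[C@H]2O[Si](C)(C)O[C@@](CC=C)(CC(O[Si](C)(C)C(C)(C)C)C#C)[C@@]12C
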